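**Retrosynthetic overview**
- The last C–C bond is a Negishi coupling between the E alkenylzirconocene from the ring A trienyne acetate and the dienyl iodide that carries ring B and ring C; one buffered desilylation then frees the ring C hydroxyl.
- The plan rests on the chain carbon bonded directly to the ring A C≡C: it carries CH3 and heads an E trisubstituted alkene in which CH3 is cis to the onward polyene. This is the pattern left by syn addition of CH3 and metal to a terminal alkyne, so the C–CH3 bond and the next sp2–sp2 bond are made in one pot from a ring A terminal 1,3-diyne and (E)-BrCH=CH–C≡C–SiMe3.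
- Ring A diyne: 4-oxoisophorone → (4R,6R)-actinol → silyl ether → enol triflate → Sonogashira coupling with Me3Si–C≡C–C≡CH → desilylation.
- Ring B/ring C iodide: actinol → enol triflate → ester → allylic alcohol → Sharpless epoxidation → aldehyde → E alkenylboronate → Suzuki coupling with 3-bromofuran-2(5H)-one → Z-selective ylidenation with (E)-3-iodo-2-methylprop-2-enal.
- Ring order: both carbocycles come intact from 4-oxoisophorone, ring B is bought as the bromobutenolide, and the oxirane on ring C (step 17) is the only ring closed.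

Key step: step 10

Remark: ring A = acetoxytrimethylcyclohexene, ring B = butenolide, ring C = epoxycyclohexanol; 3-bromofuran-2(5H)-one, Cl2CHBpin and Cp2Zr(H)Cl are taken as catalogue reagents, ZnCl2 serves as co-catalyst in steps 10 and 24, the ring A silyl ether is exchanged for the acetate before fragment union, and everything from 18 onward is handled with exclusion of light.

**Route**

Step 1
Reactants: 1 4-oxoisophorone (2,6,6-trimethylcyclohex-2-ene-1,4-dione)
Product: 2 (6R)-2,2,6-trimethylcyclohexane-1,4-dione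
Conditions: baker's yeast, sucrose, H2O, 30 °C
Reagents that add atoms: none
Why: Whole-cell ene-reductase reduction, in which the flavin enzyme adds hydride and a proton across the enedione C=C from one face and so sets the methyl-bearing carbon as (6R).

Step 2
Reactants: 2 (6R)-2,2,6-trimethylcyclohexane-1,4-dione
Product: 3 (4R,6R)-4-hydroxy-2,2,6-trimethylcyclohexan-1-one (actinol; OH trans to the C6 methyl)
Conditions: LiBH(s-Bu)3 (L-Selectride), THF, −78 °C; then H2O
Reagents that add atoms: none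
Why: Diastereoselective ketone reduction with a bulky trialkylborohydride, where the C4 carbonyl is far less hindered than C1 and hydride arrives equatorially (the axial path is blocked by the axial C2 methyl), giving the axial (4R) alcohol.

Step 3
Reactants: 3 (4R,6R)-4-hydroxy-2,2,6-trimethylcyclohexan-1-one
Product: 4 (4R,6R)-4-(tert-butyldimethylsilyloxy)-2,2,6-trimethylcyclohexan-1-one
Conditions: TBSCl, imidazole, DMF, rt
Reagents that add atoms: tert-butyldimethylsilyl chloride, CC(C)(C)[Si](C)(C)Cl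
Why: Standard silylation of a secondary alcohol, giving an ether that should survive amide base, amines and AlMe3 later on.

Step 4
Reactants: 4 (4R,6R)-4-(tert-butyldimethylsilyloxy)-2,2,6-trimethylcyclohexan-1-one
Product: 5 (4R)-4-(tert-butyldimethylsilyloxy)-2,6,6-trimethylcyclohex-1-en-1-yl trifluoromethanesulfonate
Conditions: LiN(i-Pr)2, THF, −78 °C; then PhNTf2, −78 °C → rt
Reagents that add atoms: N-phenylbis(trifluoromethanesulfonimide), O=S(=O)(N(c1ccccc1)S(=O)(=O)C(F)(F)F)C(F)(F)F
Why: Enolate formation and O-triflation, where C6 holds the only α-hydrogen so a single tetrasubstituted enol triflate forms; the C6 stereocentre is erased on purpose and C4 is untouched.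

Step 5
Reactants: 6 1,4-bis(trimethylsilyl)buta-1,3-diyne
Product: 8 buta-1,3-diyn-1-yl(trimethyl)silane, via lithium diynide Me3SiC≡CC≡CLi 7 (not isolated)
Conditions: MeLi·LiBr, Et2O, rt; then H2O, 0 °C (product kept as a solution)
Reagents that add atoms: none
Why: Nucleophilic Si–C(sp) cleavage by MeLi stops after one silyl group because the diynide anion formed resists a second attack, and protonation then gives the terminal diyne.

Step 6
Reactants: 5 (4R)-4-(tert-butyldimethylsilyloxy)-2,6,6-trimethylcyclohex-1-en-1-yl trifluoromethanesulfonate; 8 buta-1,3-diyn-1-yl(trimethyl)silane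
Product: 9 tert-butyldimethylsilyl ether of (1R)-3,5,5-trimethyl-4-[4-(trimethylsilyl)buta-1,3-diyn-1-yl]cyclohex-3-en-1-ol
Conditions: Pd(PPh3)4 (cat.), CuI (cat.), Et3N, DMF, rt
Reagents that add atoms: none
Why: Sonogashira coupling of an alkenyl triflate with a terminal alkyne, in which zerovalent palladium inserts into the C–OTf bond and the silyl cap blocks reaction at the far diyne terminus.

Step 7
Reactants: 9 tert-butyldimethylsilyl ether of (1R)-3,5,5-trimethyl-4-[4-(trimethylsilyl)buta-1,3-diyn-1-yl]cyclohex-3-en-1-ol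
Product: 10 tert-butyldimethylsilyl ether of (1R)-4-(buta-1,3-diyn-1-yl)-3,5,5-trimethylcyclohex-3-en-1-ol (ring A terminal diyne)
Conditions: K2CO3 (cat.), MeOH/THF, 0 °C; used at once
Reagents that add atoms: none
Why: Base-catalysed methanolysis of the alkynyl C–Si bond, to which the secondary silyl ether is stable.

Step 8
Reactants: 11 acetylene
Product: 12 (E)-1-bromo-2-iodoethene
Conditions: IBr, aq. HBr, 0 °C
Reagents that add atoms: iodine monobromide, BrI
Why: Electrophilic anti addition of IBr to the alkyne through a bridged iodonium ion places Br and I trans, which gives the E dihaloethene.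

Step 9
Reactants: 13 trimethylsilylacetylene; 12 (E)-1-bromo-2-iodoethene
Product: 16 (E)-(4-bromobut-3-en-1-yn-1-yl)trimethylsilane, via lithium acetylide Me3SiC≡CLi 14 (not isolated), via alkynylzinc bromide Me3SiC≡CZnBr 15 (not isolated)
Conditions: n-BuLi, THF, −78 °C; ZnBr2, 0 °C; then 12, Pd(PPh3)4 (cat.), 0 °C → rt
Reagents that add atoms: none
Why: Negishi alkynylation in which zerovalent palladium inserts only into the weaker C–I bond and coupling proceeds with retention, leaving the E C–Br bond for the key step.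

Step 10
Reactants: 10 tert-butyldimethylsilyl ether of (1R)-4-(buta-1,3-diyn-1-yl)-3,5,5-trimethylcyclohex-3-en-1-ol; 16 (E)-(4-bromobut-3-en-1-yn-1-yl)trimethylsilane
Product: 18 tert-butyldimethylsilyl ether of (1R)-3,5,5-trimethyl-4-[(3E,5E)-3-methyl-8-(trimethylsilyl)octa-3,5-diene-1,7-diyn-1-yl]cyclohex-3-en-1-ol, via alkenyl(dimethyl)alane 17 (not isolated)
Conditions: AlMe3 (2.5 equiv), Cp2ZrCl2 (0.25 equiv), ClCH2CH2Cl, 0 °C → rt; excess AlMe3 and solvent removed in vacuo; then 16, ZnCl2 (cat.), Pd(PPh3)4 (cat.), THF, rt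
Reagents that add atoms: trimethylaluminium, C[Al](C)C
Why: Proposed new method: Cp2ZrCl2 and AlMe3 form a methylzirconocene–alane pair that adds CH3 and metal syn across the terminal C≡C–H of 10 through a four-centre transition state, metal on the terminal carbon, and Zr-to-Al exchange gives alkenylalane 17 with CH3 and Al cis. The closest known reaction is the zirconium-catalysed methylalumination of terminal alkynes and terminal 1,3-enynes followed by palladium- and zinc-promoted coupling with alkenyl bromides of this type; its use on a terminal 1,3-diyne is the extension. ZnCl2 relays the alkenyl group to the divalent palladium formed by oxidative addition into the C–Br bond of 16, and reductive elimination joins the two sp2 carbons with retention at both, so the C(CH3)=CH alkene is E with CH3 cis to the onward chain and the CH=CH unit of 16 stays E. No ring is closed and no stereocentre is formed, and the silyl ether carbon is untouched. The step needs terminal over internal alkyne selectivity, which the substrate secures because the internal triple bond sits between the ring carbon next to the gem-dimethyl group and the reacting alkyne. It also needs carbometalation to outrun deprotonation of the acidic diyne C–H, which chlorinated solvent and excess AlMe3 favour, and any 10 returned from an alkynylalane on work-up can be recycled.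

Step 11
Reactants: 18 tert-butyldimethylsilyl ether of (1R)-3,5,5-trimethyl-4-[(3E,5E)-3-methyl-8-(trimethylsilyl)octa-3,5-diene-1,7-diyn-1-yl]cyclohex-3-en-1-ol
Product: 19 (1R)-3,5,5-trimethyl-4-[(3E,5E)-3-methylocta-3,5-diene-1,7-diyn-1-yl]cyclohex-3-en-1-ol
Conditions: Bu4NF, THF, 0 °C → rt
Reagents that add atoms: none
Why: Fluoride-induced desilylation cleaves both the alkynyl C–Si bond and the secondary Si–O bond, and the dienediyne has no other fluoride-labile group.

Step 12
Reactants: 19 (1R)-3,5,5-trimethyl-4-[(3E,5E)-3-methylocta-3,5-diene-1,7-diyn-1-yl]cyclohex-3-en-1-ol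
Product: 20 (1R)-3,5,5-trimethyl-4-[(3E,5E)-3-methylocta-3,5-diene-1,7-diyn-1-yl]cyclohex-3-en-1-yl acetate
Conditions: Ac2O, pyridine, DMAP (cat.), CH2Cl2, 0 °C → rt
Reagents that add atoms: acetic anhydride, CC(=O)OC(C)=O
Why: DMAP-catalysed acylation of the secondary alcohol with retention at the carbinol carbon, which installs the acetate of the target before fragment union.

Step 13
Reactants: 3 (4R,6R)-4-hydroxy-2,2,6-trimethylcyclohexan-1-one
Product: 21 (4R,6R)-2,2,6-trimethyl-4-(triethylsilyloxy)cyclohexan-1-one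
Conditions: Et3SiCl, imidazole, DMF, 0 °C → rt
Reagents that add atoms: chlorotriethylsilane, CC[Si](Cl)(CC)CC
Why: Silylation with the more labile triethylsilyl group, chosen so that the last step can be a buffered fluoride cleavage that spares acetate, oxirane and lactone.

Step 14
Reactants: 21 (4R,6R)-2,2,6-trimethyl-4-(triethylsilyloxy)cyclohexan-1-one
Product: 22 (4R)-2,6,6-trimethyl-4-(triethylsilyloxy)cyclohex-1-en-1-yl trifluoromethanesulfonate
Conditions: LiN(i-Pr)2, THF, −78 °C; then PhNTf2, −78 °C → rt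
Reagents that add atoms: N-phenylbis(trifluoromethanesulfonimide), O=S(=O)(N(c1ccccc1)S(=O)(=O)C(F)(F)F)C(F)(F)F
Why: Enolate formation at the only α-C–H and O-triflation, as in step 4, give the single tetrasubstituted enol triflate.

Step 15
Reactants: 22 (4R)-2,6,6-trimethyl-4-(triethylsilyloxy)cyclohex-1-en-1-yl trifluoromethanesulfonate
Product: 23 methyl (4R)-2,6,6-trimethyl-4-(triethylsilyloxy)cyclohex-1-ene-1-carboxylate
Conditions: CO (1 atm), MeOH, Pd(OAc)2 (cat.), PPh3, Et3N, DMF, 60 °C
Reagents that add atoms: carbon monoxide, [C-]#[O+]; methanol, CO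
Why: Palladium-catalysed alkoxycarbonylation of the enol triflate by oxidative addition, CO insertion and methanolysis of the acylpalladium.

Step 16
Reactants: 23 methyl (4R)-2,6,6-trimethyl-4-(triethylsilyloxy)cyclohex-1-ene-1-carboxylate
Product: 24 [(4R)-2,6,6-trimethyl-4-(triethylsilyloxy)cyclohex-1-en-1-yl]methanol
Conditions: i-Bu2AlH, CH2Cl2, −78 → 0 °C; aqueous work-up
Reagents that add atoms: none
Why: Hydride reduction of the conjugated ester to the allylic alcohol, with silyl ether and alkene inert.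

Step 17
Reactants: 24 [(4R)-2,6,6-trimethyl-4-(triethylsilyloxy)cyclohex-1-en-1-yl]methanol
Product: 25 [(1R,4S,6R)-2,2,6-trimethyl-4-(triethylsilyloxy)-7-oxabicyclo[4.1.0]heptan-1-yl]methanol (oxirane trans to the silyloxy group)
Conditions: t-BuOOH, Ti(Oi-Pr)4, D-(−)-diethyl tartrate, 4 Å molecular sieves, CH2Cl2, −20 °C
Reagents that add atoms: tert-butyl hydroperoxide, CC(C)(C)OO
Why: Sharpless asymmetric epoxidation of the tetrasubstituted allylic alcohol, in which the titanium tartrate from D-(−)-diethyl tartrate delivers oxygen to the face opposite the C4 silyloxy group (reagent control) and sets both oxirane carbons as (1R,6R).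

Step 18
Reactants: 25 [(1R,4S,6R)-2,2,6-trimethyl-4-(triethylsilyloxy)-7-oxabicyclo[4.1.0]heptan-1-yl]methanol
Product: 26 (1S,4S,6R)-2,2,6-trimethyl-4-(triethylsilyloxy)-7-oxabicyclo[4.1.0]heptane-1-carbaldehyde
Conditions: Dess–Martin periodinane, pyridine, CH2Cl2, 0 °C → rt
Reagents that add atoms: none
Why: Dess–Martin oxidation of the primary alcohol under buffered conditions, giving an aldehyde that has no α-hydrogen and cannot epimerise.

Step 19
Reactants: 26 (1S,4S,6R)-2,2,6-trimethyl-4-(triethylsilyloxy)-7-oxabicyclo[4.1.0]heptane-1-carbaldehyde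
Product: 27 4,4,5,5-tetramethyl-2-{(E)-2-[(1S,4S,6R)-2,2,6-trimethyl-4-(triethylsilyloxy)-7-oxabicyclo[4.1.0]heptan-1-yl]ethenyl}-1,3,2-dioxaborolane
Conditions: Cl2CHBpin, CrCl2, LiI, THF, rt
Reagents that add atoms: 2-(dichloromethyl)-4,4,5,5-tetramethyl-1,3,2-dioxaborolane, ClC(Cl)B1OC(C)(C)C(C)(C)O1
Why: Takai–Utimoto borylolefination, in which the geminal dichromium reagent from Cl2CHBpin and CrCl2 adds to the aldehyde and eliminates to the E alkenylboronate under neutral conditions that should spare oxirane and silyl ether.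

Step 20
Reactants: 27 4,4,5,5-tetramethyl-2-{(E)-2-[(1S,4S,6R)-2,2,6-trimethyl-4-(triethylsilyloxy)-7-oxabicyclo[4.1.0]heptan-1-yl]ethenyl}-1,3,2-dioxaborolane; 28 3-bromofuran-2(5H)-one
Product: 29 3-{(E)-2-[(1S,4S,6R)-2,2,6-trimethyl-4-(triethylsilyloxy)-7-oxabicyclo[4.1.0]heptan-1-yl]ethenyl}furan-2(5H)-one
Conditions: PdCl2(dppf) (cat.), K3PO4, THF/H2O, rt
Reagents that add atoms: none
Why: Suzuki–Miyaura coupling by oxidative addition into the C3–Br bond of the α-bromobutenolide, phosphate-assisted transmetalation and reductive elimination with retention of the E geometry.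

Step 21
Reactants: 30 prop-2-yn-1-ol
Product: 32 (E)-3-iodo-2-methylprop-2-en-1-ol, via alkenylalane alkoxide 31 (not isolated)
Conditions: AlMe3 (3 equiv), Cp2ZrCl2 (cat.), CH2Cl2, 0 °C → rt; then I2, THF, −30 → 0 °C
Reagents that add atoms: trimethylaluminium, C[Al](C)C; iodine, II
Why: Zirconium-catalysed methylalumination of the aluminium alkoxide of propargyl alcohol (syn, Al on the terminal carbon) and iodinolysis of the C–Al bond with retention give the E iodoalkene with I cis to CH3.

Step 22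
Reactants: 32 (E)-3-iodo-2-methylprop-2-en-1-ol
Product: 33 (E)-3-iodo-2-methylprop-2-enal
Conditions: MnO2, CH2Cl2, rt; used at once
Reagents that add atoms: none
Why: Selective oxidation of the allylic alcohol on activated MnO2, leaving alkene geometry and C–I bond untouched.

Step 23
Reactants: 29 3-{(E)-2-[(1S,4S,6R)-2,2,6-trimethyl-4-(triethylsilyloxy)-7-oxabicyclo[4.1.0]heptan-1-yl]ethenyl}furan-2(5H)-one; 33 (E)-3-iodo-2-methylprop-2-enal
Product: 36 (5Z)-5-[(2E)-3-iodo-2-methylprop-2-en-1-ylidene]-3-{(E)-2-[(1S,4S,6R)-2,2,6-trimethyl-4-(triethylsilyloxy)-7-oxabicyclo[4.1.0]heptan-1-yl]ethenyl}furan-2(5H)-one, via 2-silyloxyfuran 34 (not isolated), via aldol silyl ether 35 (not isolated)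
Conditions: TBSOTf, i-Pr2NEt, CH2Cl2, −78 → 0 °C; then DBU, 0 °C → rt
Reagents that add atoms: none
Why: One-pot vinylogous Mukaiyama aldol addition and elimination, in which 2-silyloxyfuran 34 adds through C5 to the silyl-activated aldehyde and DBU then removes the C5 proton and expels silanolate (E1cB) to give the thermodynamically favoured Z ylidene, erasing the two transient stereocentres of 35.

Step 24
Reactants: 20 (1R)-3,5,5-trimethyl-4-[(3E,5E)-3-methylocta-3,5-diene-1,7-diyn-1-yl]cyclohex-3-en-1-yl acetate; 36 (5Z)-5-[(2E)-3-iodo-2-methylprop-2-en-1-ylidene]-3-{(E)-2-[(1S,4S,6R)-2,2,6-trimethyl-4-(triethylsilyloxy)-7-oxabicyclo[4.1.0]heptan-1-yl]ethenyl}furan-2(5H)-one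
Product: 38 O-triethylsilylpyrrhoxanthin, via alkenylzirconocene chloride 37 (not isolated)
Conditions: Cp2Zr(H)Cl (1.1 equiv), THF, 0 °C → rt; then 36, ZnCl2 (cat.), Pd(PPh3)4 (cat.), THF, rt
Reagents that add atoms: none
Why: Hydrozirconation and Negishi coupling, in which Zr–H adds syn to the terminal alkyne with Zr on the terminal carbon (the internal alkyne is hindered and the acetate is reduced far more slowly) and ZnCl2-relayed transfer to the palladium inserted into the C–I bond of 36 joins the two sp2 carbons with retention, giving the all-E chain.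

Step 25
Reactants: 38 O-triethylsilylpyrrhoxanthin
Product: 39 pyrrhoxanthin (CNP0337675.1; 3S,5R,6S,3'R in carotenoid numbering)
Conditions: Bu4NF, AcOH (1:1), THF, 0 °C → rt
Reagents that add atoms: none
Why: Fluoride cleavage of the secondary triethylsilyl ether, buffered with acetic acid so that the acetate, the ylidene lactone and the vinyl oxirane should survive and no stereocentre is touched.

**Compound list**
1 | 4-oxoisophorone | CC1=CC(=O)CC(C)(C)C1=O | starting material
2 | (6R)-2,2,6-trimethylcyclohexane-1,4-dione | C[C@@H]1CC(=O)CC(C)(C)C1=O | intermediate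
3 | (4R,6R)-4-hydroxy-2,2,6-trimethylcyclohexan-1-one | O[C@@H]1C[C@@H](C)C(=O)C(C)(C)C1 | intermediate
4 | (4R,6R)-4-(tert-butyldimethylsilyloxy)-2,2,6-trimethylcyclohexan-1-one | CC(C)(C)[Si](C)(C)O[C@@H]1C[C@@H](C)C(=O)C(C)(C)C1 | intermediate
5 | (4R)-4-(tert-butyldimethylsilyloxy)-2,6,6-trimethylcyclohex-1-en-1-yl trifluoromethanesulfonate | CC(C)(C)[Si](C)(C)O[C@@H]1CC(C)=C(OS(=O)(=O)C(F)(F)F)C(C)(C)C1 | intermediate
6 | 1,4-bis(trimethylsilyl)buta-1,3-diyne | C[Si](C)(C)C#CC#C[Si](C)(C)C | starting material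
7 | lithium 4-(trimethylsilyl)buta-1,3-diyn-1-ide | [Li]C#CC#C[Si](C)(C)C | intermediate
8 | buta-1,3-diyn-1-yl(trimethyl)silane | C#CC#C[Si](C)(C)C | intermediate
9 | tert-butyldimethylsilyl ether of (1R)-3,5,5-trimethyl-4-[4-(trimethylsilyl)buta-1,3-diyn-1-yl]cyclohex-3-en-1-ol | CC(C)(C)[Si](C)(C)O[C@@H]1CC(C)=C(C#CC#C[Si](C)(C)C)C(C)(C)C1 | intermediate
10 | tert-butyldimethylsilyl ether of (1R)-4-(buta-1,3-diyn-1-yl)-3,5,5-trimethylcyclohex-3-en-1-ol | CC(C)(C)[Si](C)(C)O[C@@H]1CC(C)=C(C#CC#C)C(C)(C)C1 | intermediate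
11 | acetylene | C#C | starting material
12 | (E)-1-bromo-2-iodoethene | Br/C=C/I | intermediate
13 | trimethylsilylacetylene | C#C[Si](C)(C)C | starting material
14 | lithium (trimethylsilyl)acetylide | [Li]C#C[Si](C)(C)C | intermediate
15 | bromo[(trimethylsilyl)ethynyl]zinc | Br[Zn]C#C[Si](C)(C)C | intermediate
16 | (E)-(4-bromobut-3-en-1-yn-1-yl)trimethylsilane | Br/C=C/C#C[Si](C)(C)C | intermediate
17 | dimethyl{(1E)-4-[(4R)-4-(tert-butyldimethylsilyloxy)-2,6,6-trimethylcyclohex-1-en-1-yl]-2-methylbut-1-en-3-yn-1-yl}alane | CC(C)(C)[Si](C)(C)O[C@@H]1CC(C)=C(C#C/C(C)=C/[Al](C)C)C(C)(C)C1 | intermediate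
18 | tert-butyldimethylsilyl ether of (1R)-3,5,5-trimethyl-4-[(3E,5E)-3-methyl-8-(trimethylsilyl)octa-3,5-diene-1,7-diyn-1-yl]cyclohex-3-en-1-ol | CC(C)(C)[Si](C)(C)O[C@@H]1CC(C)=C(C#C/C(C)=C/C=C/C#C[Si](C)(C)C)C(C)(C)C1 | intermediate
19 | (1R)-3,5,5-trimethyl-4-[(3E,5E)-3-methylocta-3,5-diene-1,7-diyn-1-yl]cyclohex-3-en-1-ol | O[C@@H]1CC(C)=C(C#C/C(C)=C/C=C/C#C)C(C)(C)C1 | intermediate
20 | (1R)-3,5,5-trimethyl-4-[(3E,5E)-3-methylocta-3,5-diene-1,7-diyn-1-yl]cyclohex-3-en-1-yl acetate | CC(=O)O[C@@H]1CC(C)=C(C#C/C(C)=C/C=C/C#C)C(C)(C)C1 | intermediate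
21 | (4R,6R)-2,2,6-trimethyl-4-(triethylsilyloxy)cyclohexan-1-one | CC[Si](CC)(CC)O[C@@H]1C[C@@H](C)C(=O)C(C)(C)C1 | intermediate
22 | (4R)-2,6,6-trimethyl-4-(triethylsilyloxy)cyclohex-1-en-1-yl trifluoromethanesulfonate | CC[Si](CC)(CC)O[C@@H]1CC(C)=C(OS(=O)(=O)C(F)(F)F)C(C)(C)C1 | intermediate
23 | methyl (4R)-2,6,6-trimethyl-4-(triethylsilyloxy)cyclohex-1-ene-1-carboxylate | CC[Si](CC)(CC)O[C@@H]1CC(C)=C(C(=O)OC)C(C)(C)C1 | intermediate
24 | [(4R)-2,6,6-trimethyl-4-(triethylsilyloxy)cyclohex-1-en-1-yl]methanol | CC[Si](CC)(CC)O[C@@H]1CC(C)=C(CO)C(C)(C)C1 | intermediate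
25 | [(1R,4S,6R)-2,2,6-trimethyl-4-(triethylsilyloxy)-7-oxabicyclo[4.1.0]heptan-1-yl]methanol | OC[C@@]12O[C@]1(C)C[C@@H](O[Si](CC)(CC)CC)CC2(C)C | intermediate
26 | (1S,4S,6R)-2,2,6-trimethyl-4-(triethylsilyloxy)-7-oxabicyclo[4.1.0]heptane-1-carbaldehyde | O=C[C@@]12O[C@]1(C)C[C@@H](O[Si](CC)(CC)CC)CC2(C)C | intermediate
27 | 4,4,5,5-tetramethyl-2-{(E)-2-[(1S,4S,6R)-2,2,6-trimethyl-4-(triethylsilyloxy)-7-oxabicyclo[4.1.0]heptan-1-yl]ethenyl}-1,3,2-dioxaborolane | CC1(C)OB(/C=C/[C@@]23O[C@]2(C)C[C@@H](O[Si](CC)(CC)CC)CC3(C)C)OC1(C)C | intermediate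
28 | 3-bromofuran-2(5H)-one | O=C1OCC=C1Br | starting material
29 | 3-{(E)-2-[(1S,4S,6R)-2,2,6-trimethyl-4-(triethylsilyloxy)-7-oxabicyclo[4.1.0]heptan-1-yl]ethenyl}furan-2(5H)-one | O=C1OCC=C1/C=C/[C@@]23O[C@]2(C)C[C@@H](O[Si](CC)(CC)CC)CC3(C)C | intermediate
30 | prop-2-yn-1-ol | C#CCO | starting material
31 | (E)-Me2Al–CH=C(CH3)–CH2–O–AlMe2 (alkenylalane alkoxide) | C[Al](C)/C=C(C)/CO[Al](C)C | intermediate
32 | (E)-3-iodo-2-methylprop-2-en-1-ol | OC/C(C)=C/I | intermediate
33 | (E)-3-iodo-2-methylprop-2-enal | O=C/C(C)=C/I | intermediate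
34 | 2-(tert-butyldimethylsilyloxy)-3-{(E)-2-[(1S,4S,6R)-2,2,6-trimethyl-4-(triethylsilyloxy)-7-oxabicyclo[4.1.0]heptan-1-yl]ethenyl}furan | CC(C)(C)[Si](C)(C)Oc1occc1/C=C/[C@@]23O[C@]2(C)C[C@@H](O[Si](CC)(CC)CC)CC3(C)C | intermediate
35 | 5-[(2E)-1-(tert-butyldimethylsilyloxy)-3-iodo-2-methylprop-2-en-1-yl]-3-{(E)-2-[(1S,4S,6R)-2,2,6-trimethyl-4-(triethylsilyloxy)-7-oxabicyclo[4.1.0]heptan-1-yl]ethenyl}furan-2(5H)-one (mixture at the two new centres) | CC(C)(C)[Si](C)(C)OC(/C(C)=C/I)C1OC(=O)C(/C=C/[C@@]23O[C@]2(C)C[C@@H](O[Si](CC)(CC)CC)CC3(C)C)=C1 | intermediate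
36 | (5Z)-5-[(2E)-3-iodo-2-methylprop-2-en-1-ylidene]-3-{(E)-2-[(1S,4S,6R)-2,2,6-trimethyl-4-(triethylsilyloxy)-7-oxabicyclo[4.1.0]heptan-1-yl]ethenyl}furan-2(5H)-one | I/C=C(C)/C=C1C=C(/C=C/[C@@]23O[C@]2(C)C[C@@H](O[Si](CC)(CC)CC)CC3(C)C)C(=O)O/1 | intermediate
37 | chlorobis(cyclopentadienyl){(1E,3E,5E)-8-[(4R)-4-acetoxy-2,6,6-trimethylcyclohex-1-en-1-yl]-6-methylocta-1,3,5-trien-7-yn-1-yl}zirconium | CC(=O)O[C@@H]1CC(C)=C(C#C/C(C)=C/C=C/C=C/[Zr](Cl)(C2C=CC=C2)C2C=CC=C2)C(C)(C)C1 | intermediate
38 | O-triethylsilylpyrrhoxanthin | CC(=O)O[C@@H]1CC(C)=C(C#C/C(C)=C/C=C/C=C/C=C(C)/C=C2C=C(/C=C/[C@@]34O[C@]3(C)C[C@@H](O[Si](CC)(CC)CC)CC4(C)C)C(=O)O/2)C(C)(C)C1 | intermediate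
39 | pyrrhoxanthin (CNP0337675.1) | CC(=O)O[C@@H]1CC(C)=C(C#C/C(C)=C/C=C/C=C/C=C(C)/C=C2C=C(/C=C/[C@@]34O[C@]3(C)C[C@@H](O)CC4(C)C)C(=O)O/2)C(C)(C)C1 | target

**Step count and risks**

Total step count: 25. Longest linear sequence: 13 steps (1, 2, 13 to 20, 23, 24, 25).

Steps most likely to fail:

1. Step 10 (proposed new method). The alane may deprotonate the acidic diyne C–H instead of adding across it, addition may reach the internal triple bond or occur twice, or methyl may transfer in place of alkenyl in the coupling. The fallback uses known chemistry and sets out from triflate 5. Sonogashira coupling (Pd(PPh3)4, CuI, Et3N) with purchased (E)-3-methylpent-2-en-4-yn-1-ol, whose E alkene already holds CH3 and the alkyne in the required relationship, should give the ring A enynol F1. MnO2 oxidation should give the enynal F2, and Takai iodo-olefination (CHI3, CrCl2, THF) the E dienyl iodide F3. Sonogashira coupling of F3 with trimethylsilylacetylene 13 comes back to the route at 18.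

2. Step 23. The silyl triflate may open the fully substituted oxirane, the basic elimination may open the vinyl oxirane through the extended enolate, or the elimination may give incomplete Z selectivity. The fallback attaches ring C last and sets out from 28 and 33. The same silyl triflate and DBU sequence, now with no oxirane present, should pass through 3-bromo-2-(tert-butyldimethylsilyloxy)furan F4 and the aldol silyl ether F5 to the bromo iodo ylidenebutenolide F6. Negishi coupling of 37 (made from 20 as in step 24) at the C–I bond only should give the bromobutenolide polyene F7. Suzuki coupling of F7 with boronate 27 under the conditions of step 20 comes back to the route at 38.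

3. Step 24. Cp2Zr(H)Cl may reduce the acetate, hydrometalation may occur at other π bonds, or the organometallic may undergo protonolysis or loss of E geometry before it couples. The fallback sets out from 20. Hydroboration of the terminal alkyne with pinacolborane, catalysed by dicyclohexylborane, should give the E alkenylboronate F8. Suzuki–Miyaura coupling of F8 with 36 (Pd(PPh3)4, K3PO4, THF/H2O, rt) comes back to the route at 38.

Further compounds
F1 | step 10 | (2E)-5-[(4R)-4-(tert-butyldimethylsilyloxy)-2,6,6-trimethylcyclohex-1-en-1-yl]-3-methylpent-2-en-4-yn-1-ol | CC(C)(C)[Si](C)(C)O[C@@H]1CC(C)=C(C#C/C(C)=C/CO)C(C)(C)C1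
F2 | step 10 | (2E)-5-[(4R)-4-(tert-butyldimethylsilyloxy)-2,6,6-trimethylcyclohex-1-en-1-yl]-3-methylpent-2-en-4-ynal | CC(C)(C)[Si](C)(C)O[C@@H]1CC(C)=C(C#C/C(C)=C/C=O)C(C)(C)C1
F3 | step 10 | tert-butyldimethylsilyl ether of (1R)-4-[(3E,5E)-6-iodo-3-methylhexa-3,5-dien-1-yn-1-yl]-3,5,5-trimethylcyclohex-3-en-1-ol | CC(C)(C)[Si](C)(C)O[C@@H]1CC(C)=C(C#C/C(C)=C/C=C/I)C(C)(C)C1
F4 | step 23 | 3-bromo-2-(tert-butyldimethylsilyloxy)furan | CC(C)(C)[Si](C)(C)Oc1occc1Br
F5 | step 23 | 3-bromo-5-[(2E)-1-(tert-butyldimethylsilyloxy)-3-iodo-2-methylprop-2-en-1-yl]furan-2(5H)-one | CC(C)(C)[Si](C)(C)OC(/C(C)=C/I)C1OC(=O)C(Br)=C1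
F6 | step 23 | (5Z)-3-bromo-5-[(2E)-3-iodo-2-methylprop-2-en-1-ylidene]furan-2(5H)-one | I/C=C(C)/C=C1C=C(Br)C(=O)O/1
F7 | step 23 | (1R)-4-[(3E,5E,7E,9E)-10-[(2Z)-4-bromo-5-oxofuran-2(5H)-ylidene]-3,9-dimethyldeca-3,5,7,9-tetraen-1-yn-1-yl]-3,5,5-trimethylcyclohex-3-en-1-yl acetate | CC(=O)O[C@@H]1CC(C)=C(C#C/C(C)=C/C=C/C=C/C=C(C)/C=C2C=C(Br)C(=O)O/2)C(C)(C)C1
F8 | step 24 | (1R)-3,5,5-trimethyl-4-[(3E,5E,7E)-3-methyl-8-(4,4,5,5-tetramethyl-1,3,2-dioxaborolan-2-yl)octa-3,5,7-trien-1-yn-1-yl]cyclohex-3-en-1-yl acetate | CC(=O)O[C@@H]1CC(C)=C(C#C/C(C)=C/C=C/C=C/B2OC(C)(C)C(C)(C)O2)C(C)(C)C1
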